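## Assumptions and remarks on the chemistry

- Chroman numbering is used throughout: O1, C2, C3, C4, C4a, C5 to C8, C8a; ring A is the fused benzo ring, ring B the aryl group on C2 (C1' to C6'). Read this way, target 25 is (2R,3R,4S): ring B trans to isopropyl, isopropyl cis to isobutyl.
- Tracing the configuration through two retentive borylations and two invertive 1,2-shifts, boronic ester 15 must be (3R,4S) and both carbenoids must be S. Both are therefore made with (−)-sparteine; the (+)-surrogate is not needed.
- The six phenol oxygens are carried as methyl ethers. They are the smallest groups that can stand ortho to the reacting boron, and all are removed in the operation that closes the pyran ring.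
- The first 1,2-shift is run without a magnesium salt, so that the second carbenoid meets no Lewis acid in the pot.
- (2,4,6-Trimethoxyphenyl)methanol 16 is assumed to be a catalogue compound.

## Structural features

Sideroxylonal A (25) is a 2-arylchroman: a dihydropyran ring (O1, C2, C3, C4, C4a, C8a) is fused to ring A through C4a–C8a and carries ring B on C2. Both arenes are hexasubstituted phloroglucinols: ring A has hydroxyl groups at C5 and C7, formyl groups at C6 and C8 and its third oxygen as O1; ring B has hydroxyl groups at C2', C4', C6' and formyl groups at C3' and C5'. C2, C3 and C4 are three contiguous CH stereocentres bearing ring B, isopropyl and isobutyl; ring B and isopropyl are equatorial and the cis isobutyl group is pseudoaxial, turned away from the C5 oxygen. The fragile parts are the four salicylaldehyde-type formyl groups, the five acidic phenols and the O1–C2 bond, a benzylic aryl ether next to a phloroglucinol ring that ionises easily in acid. Because of this lability C2 can be left to equilibrate, but the aldehydes and the free phenols have to appear late. The real difficulty is the C3/C4 pair: two neighbouring tertiary carbons with only branched alkyl groups, no heteroatom to direct a reagent, wedged between two arenes substituted in both ortho positions. The key step uses the fact that C4a–C4–C3 is an unbranched chain leaving ring A at C4a with exactly one alkyl group on each carbon. That is the pattern left by two successive one-carbon insertions into an aryl C–B bond, and the boron that remains on C3 is the handle for C2.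

## Logic of the disconnections

25 to 23. The four aryl–CHO bonds (at C6, C8, C3', C5') are cut first, because aldehydes tolerate neither the organolithium and boron chemistry nor the ether cleavage. The gain is a substrate without electrophilic groups. The four sites are the only free ring carbons and each lies between two oxygens, so no regiochemical choice arises. The demand is a fourfold electrophilic substitution that goes to completion on a free polyphenol without opening O1–C2.

23 to 22. The O1–C2 bond is cut and the six phenolic hydrogens are exchanged for methyl groups. The cation at C2 is stabilised by ring B and is captured by an ortho oxygen of ring A; because the closure is reversible in acid, ring B settles trans to isopropyl. The gain is an open-chain carbinol whose C2 configuration is irrelevant. The demand is that ionisation is followed by ring closure faster than by loss of the C3 hydrogen or by intermolecular arylation.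

22 to 15 and 18. The C2–C3 bond is cut, with the C2–O bond traced back to a C2–B bond in 21. A third one-carbon insertion into the C3–B bond of 15 brings C2 and ring B as one achiral reagent, with retention at C3. The gain is that ring B arrives fully formed and no stereocontrol is needed at C2. The demand is that a very crowded secondary boronic ester accepts a benzylic carbenoid substituted in both ortho positions.

15 to 3, 5 and 9. The C3–C4 and C4–C4a bonds are cut. Each carbon is inserted as a configurationally defined carbenoid, so C4 and C3 are set one at a time by the reagent and not by the substrate. The gain is three achiral building blocks, each one step from commercial material. The demand is two additions to hindered boron in one pot, each exactly once, with no loss of carbenoid configuration.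

3 to 1. The C4a–B bond is cut; the ring hydrogen between two methoxy groups is the most acidic site and all three such sites are equivalent. The demand is only that the electron-rich aryl boronic ester is not protodeboronated during isolation.

5 to 4, and 18 to 16. The carbamate O–C(=O) bonds are cut. The carbamoyl group is both the directing group for α-lithiation and the leaving group of the 1,2-shift. The demand on 18 is base-only handling, since its benzylic C–O bond ionises in acid.

9 to 6 and 7. The ester O–C(=O) bond is cut. The hindered aroyl group resists attack by the base and leaves more readily than a carbamate, which the crowded second insertion requires.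

## Other disconnections considered

Alternative 1: The cut is O1–C8a. The precursor would be the open-chain carbinol A2, with fluorine at C8a of ring A, all four formyl groups in place and all phenols as methyl ethers. With K2CO3 in N,N-dimethylformamide its C2 alkoxide adds to C8a, which is activated by the formyl groups ortho (C8) and para (C6) to it, and loss of fluoride from the Meisenheimer adduct closes the pyran ring to give the penta-O-methyl ether A1.
- In favour: addition–elimination on a doubly activated fluoroarene is dependable. The C2–O bond is never broken, so C2 keeps the configuration of A2 and C3 cannot be lost through an elimination. Only five methyl ethers, each ortho to a formyl group and open to chelation-assisted cleavage with BCl3, separate A1 from 25.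
- Better than the chosen plan on the end-game, which must formylate a free polyphenol four times.
- Against: A2 holds all three stereocentres in open-chain form, including C2, which the chosen plan obtains by equilibration. The aldehydes must be masked through the chain-building steps or installed on an ionisable acyclic carbinol. The alkoxide could also transfer hydride to a neighbouring aldehyde.
- Comparison: structurally it solves the easy heteroatom bond and leaves the C3/C4 problem open. Mechanistically its polar ring closure is at least the equal of the SN1 closure in step 7. In step economy it is expected to be longer, because of the masking or late installation of four aldehydes on A2.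

Alternative 2: The cuts are C8a–O1, C4a–C4 and O1–C2, made in one cascade. The aryne released by CsF from silyl triflate A5 would add across the C=O bond of enone A4; the benzoxete opens to an ortho-quinone methide and oxa-6π electrocyclisation gives 2H-chromene A3. The methoxy group next to the aryne bond directs oxygen to the distal carbon, which gives the required 5,7-pattern.
- In favour: three bonds and the pyran ring form in one step, and A4 is one aldol condensation away from two commercial carbonyl compounds. A cis-hydrogenation of the C3=C4 bond of A3 would give the required 3,4-cis relationship, and C2 could then be equilibrated in acid as in the chosen plan.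
- Better than the chosen plan on convergence and step count to the carbon skeleton.
- Against: aryne addition across C=O is established mainly for aldehydes and formamides, and a hindered ketone is a poor partner. A3 is racemic. Its C3=C4 bond is tetrasubstituted, lies between a peri methoxy group and ring B and has no directing group, so an enantioselective hydrogenation with the catalyst overriding the C2 centre is a weak point.
- Comparison: the alternative builds the ring first and leaves both difficult stereocentres to one hard reduction. The chosen plan sets them first, by stereospecific 1,2-shifts, and closes the ring afterwards. The end-game (ether cleavage and formylation) is the same in both.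

Alternative 3: The cuts are C1'–C6', C2'–C3' and C5'–C6' of ring B. Heating silyl ynol ether A7 with cyclobutenone A8 would open A8 to a vinylketene, which adds to the ynol ether in a [2+2] sense; a second four-electron opening, six-electron closure and tautomerisation give phenol A6, with both future formyl carbons of ring B present as methyl groups.
- In favour: the benzannulation places six different substituents on ring B without any electrophilic substitution. Ring B is not yet a free phloroglucinol while it is attached, so C2 does not ionise during the key step.
- Equal or better on regiochemical definition of ring B and on the kinetic security of C2.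
- Against: ring B is symmetrical and commercially available in the right oxygenation pattern, so the regiocontrol buys nothing here. A7 presupposes a chroman with all three stereocentres and a C2 ynol ether. Two aryl methyl groups must later be oxidised to aldehydes on an electron-rich ring beside the oxidisable C2–H, ring A needs a separate formylation, and ethyl, silyl and methyl ethers must all be removed.
- Comparison: structurally it spends its key step on the one part of the molecule that needs no synthesis. Mechanistically the pericyclic cascade is as reliable as the chosen 1,2-shifts. In step economy it is clearly the longest of the four plans.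

Key step: step 4

## Route

Step 1
Reactants: 1 1,3,5-trimethoxybenzene
Product: 3 2-(2,4,6-trimethoxyphenyl)-4,4,5,5-tetramethyl-1,3,2-dioxaborolane, via 2,4,6-trimethoxyphenyllithium 2 (not isolated)
Conditions: nBuLi, THF, 0 °C → rt, 2 h; iPrOBpin, −78 °C → rt; aq. NH4Cl
Reagents that add atoms: 2-isopropoxy-4,4,5,5-tetramethyl-1,3,2-dioxaborolane, CC(C)OB1OC(C)(C)C(C)(C)O1
Why: Directed ortho-lithiation followed by electrophilic borylation: nBuLi removes the ring hydrogen between two methoxy groups and aryllithium 2 displaces isopropoxide from the borate. The three ring positions are equivalent, so only one product is possible.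

Step 2
Reactants: 4 3-methylbutan-1-ol
Product: 5 3-methylbutyl N,N-diisopropylcarbamate
Conditions: iPr2NCOCl, Et3N, CH2Cl2, reflux
Reagents that add atoms: N,N-diisopropylcarbamoyl chloride, CC(C)N(C(C)C)C(Cl)=O
Why: O-Carbamoylation of a primary alcohol (nucleophilic acyl substitution). The carbamate is the directing group for the later α-lithiation and the leaving group of the first 1,2-shift.

Step 3
Reactants: 6 2-methylpropan-1-ol; 7 2,4,6-triisopropylbenzoyl chloride
Product: 9 2-methylpropyl 2,4,6-triisopropylbenzoate, via sodium 2-methylpropan-1-olate 8 (not isolated)
Conditions: NaH, THF, 0 °C → rt; 7, reflux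
Reagents that add atoms: none
Why: Esterification of an alkoxide with a hindered aroyl chloride (nucleophilic acyl substitution). The two ortho isopropyl groups that slow this step are what later protect the carbonyl group from sBuLi.

Step 4
Reactants: 5 3-methylbutyl N,N-diisopropylcarbamate; 3 2-(2,4,6-trimethoxyphenyl)-4,4,5,5-tetramethyl-1,3,2-dioxaborolane; 9 2-methylpropyl 2,4,6-triisopropylbenzoate
Product: 15 2-[(3R,4S)-2,6-dimethyl-4-(2,4,6-trimethoxyphenyl)heptan-3-yl]-4,4,5,5-tetramethyl-1,3,2-dioxaborolane, via lithiated carbamate 10 (not isolated), via first boronate complex 11 (not isolated), via benzylic boronic ester 12 (not isolated), via lithiated benzoate 13 (not isolated), via second boronate complex 14 (not isolated)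
Conditions: a) 5 (1.3 equiv), sBuLi, (−)-sparteine, Et2O, −78 °C, 5 h; 3 (1.0 equiv), −78 °C, 2 h; then reflux, 16 h; b) cooled solution added to 13 [9 (2.0 equiv), sBuLi, (−)-sparteine, Et2O, −78 °C, 5 h]; −78 °C, 3 h; MgBr2 in MeOH, −78 °C → rt
Reagents that add atoms: none
Why: Iterative lithiation–borylation (assembly-line homologation); the closest known reaction type is the one-pot, reagent-controlled homologation of boronic esters with sparteine-derived lithiated carbamates and hindered benzoates. sBuLi/(−)-sparteine removes the pro-S proton of 5 to give configurationally stable (S)-10, which attacks boron of 3 with retention to give 11; on warming, the electron-rich aryl group shifts from boron to carbon anti to the departing carbamate (inversion at carbon), forming C4–C4a in (R)-12. Lithiated benzoate 13, made the same way from 9 and also S, adds to 12 with retention to give 14; the benzylic carbon C4 then migrates with retention while the benzoate leaves with inversion at the carbenoid carbon, forming C3–C4 in (3R,4S)-15. No ring is closed. C4 is controlled only by the sense of deprotonation of 5 and C3 only by that of 9, both fixed by (−)-sparteine, and both 1,2-shifts are stereospecific; any minor enantiomer of either carbenoid should end up mainly in a separable diastereomer. The step needs exactly one insertion per stage: 3 is the limiting reagent, so none is left to intercept 13, and 11 should not rearrange until surplus 10 has decomposed on warming, which prevents double insertion. It also needs the second shift to outrun reversal of the crowded boronate 14: the triisopropylbenzoate is a better leaving group than a carbamate, and MgBr2 in MeOH accelerates the shift while methanol protonates any 13 set free, so that eroded carbenoid cannot add again. Running the first shift thermally keeps Lewis acid out of the pot until 14 has formed, and the methyl ethers keep the ortho positions around boron as small as possible.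

Step 5
Reactants: 16 (2,4,6-trimethoxyphenyl)methanol
Product: 18 (2,4,6-trimethoxyphenyl)methyl N,N-diisopropylcarbamate, via sodium alkoxide 17 (not isolated)
Conditions: NaH, THF, 0 °C; iPr2NCOCl, rt → 50 °C
Reagents that add atoms: N,N-diisopropylcarbamoyl chloride, CC(C)N(C(C)C)C(Cl)=O
Why: O-Carbamoylation through the sodium alkoxide (nucleophilic acyl substitution). Base-only conditions are used because the electron-rich benzylic C–O bond of 16 and 18 ionises in acid.

Step 6
Reactants: 18 (2,4,6-trimethoxyphenyl)methyl N,N-diisopropylcarbamate; 15 2-[(3R,4S)-2,6-dimethyl-4-(2,4,6-trimethoxyphenyl)heptan-3-yl]-4,4,5,5-tetramethyl-1,3,2-dioxaborolane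
Product: 22 (1RS,2R,3S)-5-methyl-2-(propan-2-yl)-1,3-bis(2,4,6-trimethoxyphenyl)hexan-1-ol, via lithiated benzylic carbamate 19 (not isolated), via third boronate complex 20 (not isolated), via C2 boronic ester 21 (not isolated)
Conditions: 18, sBuLi, TMEDA, Et2O, −78 °C, 30 min; 15, −78 °C, 2 h; → rt, then 40 °C; NaOH, H2O2, THF/H2O, 0 °C → rt
Reagents that add atoms: hydrogen peroxide, OO
Why: Lithiation–borylation with a primary benzylic carbamate followed by boronate oxidation: the carbamate directs benzylic lithiation of 18, racemic carbenoid 19 adds to boron of 15, and C3 migrates with retention as the benzylic carbamate leaves to give 21; alkaline H2O2 then replaces boron by oxygen with retention. C3 and C4 are untouched; C2 forms as a mixture of epimers, which does not matter because it is reset in step 7.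

Step 7
Reactants: 22 (1RS,2R,3S)-5-methyl-2-(propan-2-yl)-1,3-bis(2,4,6-trimethoxyphenyl)hexan-1-ol
Product: 23 (2R,3R,4S)-4-(2-methylpropyl)-3-(propan-2-yl)-2-(2,4,6-trihydroxyphenyl)-3,4-dihydro-2H-chromene-5,7-diol
Conditions: BBr3, CH2Cl2 (dilute), −78 → 0 °C; MeOH; then HCl (cat.), MeOH, rt
Reagents that add atoms: none
Why: Lewis-acid ether cleavage combined with an SN1 ring closure: BBr3 ionises the C2 carbinol to a benzylic cation stabilised by ring B, an ortho oxygen of ring A closes the six-membered ring (as the methyl ether with loss of bromomethane, or as the phenol once freed), and the remaining methyl ethers are cleaved. C2 is set here under thermodynamic control, because O1–C2 ionises again in acid and the isomer with ring B and isopropyl both equatorial (2,3-trans) and isobutyl pseudoaxial is the most stable. C3 and C4 carry no leaving group and are not affected.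

Step 8
Reactants: 23 (2R,3R,4S)-4-(2-methylpropyl)-3-(propan-2-yl)-2-(2,4,6-trihydroxyphenyl)-3,4-dihydro-2H-chromene-5,7-diol
Product: 25 sideroxylonal A, via tetrakis(iminium) chloride 24 (not isolated)
Conditions: POCl3, DMF, 1,4-dioxane, 0 °C → rt; then H2O, 50 °C
Reagents that add atoms: N,N-dimethylformamide, CN(C)C=O; water, O
Why: Vilsmeier–Haack formylation (electrophilic aromatic substitution by the chloroiminium ion, then hydrolysis of aryl iminium salt 24): C6, C8, C3' and C5' are the only unsubstituted ring carbons and each lies between two oxygen substituents, so exhaustive reaction can lead only to 25. No stereocentre is formed, and each formyl group makes the rings less electron-rich and the O1–C2 bond less prone to ionise.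

## Compound list

1 | 1,3,5-trimethoxybenzene | COc1cc(OC)cc(OC)c1 | starting material
2 | 2,4,6-trimethoxyphenyllithium | [Li]c1c(OC)cc(OC)cc1OC | intermediate
3 | 2-(2,4,6-trimethoxyphenyl)-4,4,5,5-tetramethyl-1,3,2-dioxaborolane | COc1cc(OC)c(B2OC(C)(C)C(C)(C)O2)c(OC)c1 | intermediate
4 | 3-methylbutan-1-ol | CC(C)CCO | starting material
5 | 3-methylbutyl N,N-diisopropylcarbamate | CC(C)CCOC(=O)N(C(C)C)C(C)C | intermediate
6 | 2-methylpropan-1-ol | CC(C)CO | starting material
7 | 2,4,6-triisopropylbenzoyl chloride | CC(C)c1cc(C(C)C)c(C(Cl)=O)c(C(C)C)c1 | starting material
8 | sodium 2-methylpropan-1-olate | [Na+].CC(C)C[O-] | intermediate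
9 | 2-methylpropyl 2,4,6-triisopropylbenzoate | CC(C)COC(=O)c1c(C(C)C)cc(C(C)C)cc1C(C)C | intermediate
10 | (1S)-1-lithio-3-methylbutyl N,N-diisopropylcarbamate, as its (−)-sparteine complex | CC(C)C[C@H]([Li])OC(=O)N(C(C)C)C(C)C | intermediate
11 | lithium [(1S)-1-(diisopropylcarbamoyloxy)-3-methylbutyl](2,4,6-trimethoxyphenyl)(pinacolato)borate | [Li+].CC(C)C[C@H]([B-]1(c2c(OC)cc(OC)cc2OC)OC(C)(C)C(C)(C)O1)OC(=O)N(C(C)C)C(C)C | intermediate
12 | 2-[(1R)-3-methyl-1-(2,4,6-trimethoxyphenyl)butyl]-4,4,5,5-tetramethyl-1,3,2-dioxaborolane | CC(C)C[C@H](c1c(OC)cc(OC)cc1OC)B1OC(C)(C)C(C)(C)O1 | intermediate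
13 | (1S)-1-lithio-2-methylpropyl 2,4,6-triisopropylbenzoate, as its (−)-sparteine complex | CC(C)[C@H]([Li])OC(=O)c1c(C(C)C)cc(C(C)C)cc1C(C)C | intermediate
14 | lithium [(1S)-2-methyl-1-(2,4,6-triisopropylbenzoyloxy)propyl][(1R)-3-methyl-1-(2,4,6-trimethoxyphenyl)butyl](pinacolato)borate | [Li+].CC(C)C[C@H](c1c(OC)cc(OC)cc1OC)[B-]1([C@@H](C(C)C)OC(=O)c2c(C(C)C)cc(C(C)C)cc2C(C)C)OC(C)(C)C(C)(C)O1 | intermediate
15 | 2-[(3R,4S)-2,6-dimethyl-4-(2,4,6-trimethoxyphenyl)heptan-3-yl]-4,4,5,5-tetramethyl-1,3,2-dioxaborolane | CC(C)C[C@H](c1c(OC)cc(OC)cc1OC)[C@@H](C(C)C)B1OC(C)(C)C(C)(C)O1 | intermediate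
16 | (2,4,6-trimethoxyphenyl)methanol | COc1cc(OC)c(CO)c(OC)c1 | starting material
17 | sodium (2,4,6-trimethoxyphenyl)methanolate | [Na+].COc1cc(OC)c(C[O-])c(OC)c1 | intermediate
18 | (2,4,6-trimethoxyphenyl)methyl N,N-diisopropylcarbamate | COc1cc(OC)c(COC(=O)N(C(C)C)C(C)C)c(OC)c1 | intermediate
19 | lithio(2,4,6-trimethoxyphenyl)methyl N,N-diisopropylcarbamate (racemic, TMEDA complex) | [Li]C(OC(=O)N(C(C)C)C(C)C)c1c(OC)cc(OC)cc1OC | intermediate
20 | lithium [(diisopropylcarbamoyloxy)(2,4,6-trimethoxyphenyl)methyl][(3R,4S)-2,6-dimethyl-4-(2,4,6-trimethoxyphenyl)heptan-3-yl](pinacolato)borate (both epimers at the carbamate carbon) | [Li+].CC(C)C[C@H](c1c(OC)cc(OC)cc1OC)[C@@H](C(C)C)[B-]1(C(OC(=O)N(C(C)C)C(C)C)c2c(OC)cc(OC)cc2OC)OC(C)(C)C(C)(C)O1 | intermediate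
21 | 2-[(1RS,2R,3S)-5-methyl-2-(propan-2-yl)-1,3-bis(2,4,6-trimethoxyphenyl)hexyl]-4,4,5,5-tetramethyl-1,3,2-dioxaborolane | CC(C)C[C@H](c1c(OC)cc(OC)cc1OC)[C@@H](C(C)C)C(B1OC(C)(C)C(C)(C)O1)c1c(OC)cc(OC)cc1OC | intermediate
22 | (1RS,2R,3S)-5-methyl-2-(propan-2-yl)-1,3-bis(2,4,6-trimethoxyphenyl)hexan-1-ol | CC(C)C[C@H](c1c(OC)cc(OC)cc1OC)[C@@H](C(C)C)C(O)c1c(OC)cc(OC)cc1OC | intermediate
23 | (2R,3R,4S)-4-(2-methylpropyl)-3-(propan-2-yl)-2-(2,4,6-trihydroxyphenyl)-3,4-dihydro-2H-chromene-5,7-diol | CC(C)C[C@@H]1c2c(O)cc(O)cc2O[C@@H](c2c(O)cc(O)cc2O)[C@@H]1C(C)C | intermediate
24 | tetrakis(N,N-dimethyliminiomethyl) derivative of 23 at C6, C8, C3' and C5', tetrachloride | CC(C)C[C@@H]1c2c(O)c(C=[N+](C)C)c(O)c(C=[N+](C)C)c2O[C@@H](c2c(O)c(C=[N+](C)C)c(O)c(C=[N+](C)C)c2O)[C@@H]1C(C)C.[Cl-].[Cl-].[Cl-].[Cl-] | intermediate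
25 | sideroxylonal A, (2R,3R,4S)-2-(3,5-diformyl-2,4,6-trihydroxyphenyl)-5,7-dihydroxy-4-(2-methylpropyl)-3-(propan-2-yl)-3,4-dihydro-2H-chromene-6,8-dicarbaldehyde | CC(C)C[C@@H]1c2c(O)c(C=O)c(O)c(C=O)c2O[C@@H](c2c(O)c(C=O)c(O)c(C=O)c2O)[C@@H]1C(C)C | target

## Step count and least certain steps

Total step count: 8 (steps 1 to 8; steps 1, 2, 3 and 5 are one-step preparations of the four building blocks).
Longest linear sequence: 5 steps (1 → 3 → 15 → 22 → 23 → 25, that is steps 1, 4, 6, 7 and 8).

Step 4 (key step). The most likely failure is incomplete addition of the sparteine-bound carbenoid 13 to the crowded boron of 12, which carries a secondary benzylic carbon with both ortho positions substituted. The boronate 14 may also revert with loss of stereochemical fidelity, or the first 1,2-shift may be sluggish without a Lewis acid. Fallback: the two insertions are separated.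
- Stage a is run alone, with MgBr2·OEt2 to drive the shift if needed, and 12 is isolated.
- 9 is lithiated as before and quenched with Me3SnCl (retention) to give the stannane (1S)-2-methyl-1-(trimethylstannyl)propyl 2,4,6-triisopropylbenzoate F1, which can be purified and enriched.
- Tin–lithium exchange on F1 with nBuLi at −78 °C sets free 13 without diamine. This smaller carbenoid is the type known to add to hindered secondary boronic esters; addition to 12 and warming give 15.
- The fallback sets out from 9 and 12 and returns to the route at 15.

Step 6. The most likely failure is that boronate formation does not take place, because the C3 boron of 15 is flanked by two branched carbons and carbenoid 19 has two ortho methoxy groups. Competing ring lithiation of 18 and migration of a pinacol oxygen in place of C3 are further risks. Fallback: the one-carbon unit and ring B are brought in separately by a Matteson homologation.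
- From 15, LiCHCl2 (CH2Cl2, nBuLi, THF, −100 °C), then ZnCl2 and warming, gives the α-chloro boronic ester 2-[(1RS,2R,3S)-1-chloro-5-methyl-2-(propan-2-yl)-3-(2,4,6-trimethoxyphenyl)hexyl]-4,4,5,5-tetramethyl-1,3,2-dioxaborolane F2.
- Aryllithium 2, made as in step 1, adds to boron of F2 at −78 °C, and on warming the aryl group displaces chloride to give 21.
- 21 is oxidised as in step 6 to 22. The fallback sets out from 15 and returns at 21.

Step 7. The most likely failure is that the C2 cation, formed under a strong Lewis acid while the ethers are still being cleaved, loses the C3 hydrogen and is reprotonated (erosion at C3) or arylates a second molecule. Acid cleavage of the C1'–C2 bond after ring closure is a further risk. Fallback: ring closure and ether cleavage are separated.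
- From 22, Me3SiBr in CH2Cl2 at −40 °C ionises the carbinol under mild conditions; the neighbouring methoxy oxygen of ring A captures the cation and bromide removes its methyl group. This gives (2R,3R,4S)-5,7-dimethoxy-4-(2-methylpropyl)-3-(propan-2-yl)-2-(2,4,6-trimethoxyphenyl)-3,4-dihydro-2H-chromene F3, a stable compound whose configuration can be checked.
- The five remaining ethers of F3 are then cleaved with BCl3 and Bu4NI (CH2Cl2, −78 → 0 °C) to give 23.
- The fallback sets out from 22 and returns at 23.

Step 8. The most likely failure is incomplete substitution: the first formyl group on each ring slows the second, most of all on ring A, which has only two free hydroxyl groups, so mixtures of partly formylated material may result. Opening of O1–C2 by the HCl formed is a lesser risk. Fallback: a Rieche formylation on 23 (Cl2CHOMe, TiCl4, CH2Cl2, −20 °C → rt, then aqueous hydrolysis).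
- The phenols are first converted into titanium phenoxides, which bind the α-chloro ether and deliver it to the ortho carbon.
- This is a Friedel–Crafts alkylation followed by hydrolysis, not an iminium substitution, and a stronger electrophile results.
- The fallback sets out from 23 and returns at 25; no new compound arises on the way (entry F0).

## Further compounds

F1 | step 4 | (1S)-2-methyl-1-(trimethylstannyl)propyl 2,4,6-triisopropylbenzoate | CC(C)[C@H]([Sn](C)(C)C)OC(=O)c1c(C(C)C)cc(C(C)C)cc1C(C)C
F2 | step 6 | 2-[(1RS,2R,3S)-1-chloro-5-methyl-2-(propan-2-yl)-3-(2,4,6-trimethoxyphenyl)hexyl]-4,4,5,5-tetramethyl-1,3,2-dioxaborolane | CC(C)C[C@H](c1c(OC)cc(OC)cc1OC)[C@@H](C(C)C)C(Cl)B1OC(C)(C)C(C)(C)O1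
F3 | step 7 | (2R,3R,4S)-5,7-dimethoxy-4-(2-methylpropyl)-3-(propan-2-yl)-2-(2,4,6-trimethoxyphenyl)-3,4-dihydro-2H-chromene | CC(C)C[C@@H]1c2c(OC)cc(OC)cc2O[C@@H](c2c(OC)cc(OC)cc2OC)[C@@H]1C(C)C
F0 | step 8 | none | none
A1 | alternative 1 | sideroxylonal A penta-O-methyl ether, (2R,3R,4S)-2-(3,5-diformyl-2,4,6-trimethoxyphenyl)-5,7-dimethoxy-4-(2-methylpropyl)-3-(propan-2-yl)-3,4-dihydro-2H-chromene-6,8-dicarbaldehyde | CC(C)C[C@@H]1c2c(OC)c(C=O)c(OC)c(C=O)c2O[C@@H](c2c(OC)c(C=O)c(OC)c(C=O)c2OC)[C@@H]1C(C)C
A2 | alternative 1 | 5-[(1R,2R,3S)-3-(2-fluoro-3,5-diformyl-4,6-dimethoxyphenyl)-1-hydroxy-5-methyl-2-(propan-2-yl)hexyl]-2,4,6-trimethoxybenzene-1,3-dicarbaldehyde | CC(C)C[C@H](c1c(OC)c(C=O)c(OC)c(C=O)c1F)[C@@H](C(C)C)[C@@H](O)c1c(OC)c(C=O)c(OC)c(C=O)c1OC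
A3 | alternative 2 | 5,7-dimethoxy-4-(2-methylpropyl)-3-(propan-2-yl)-2-(2,4,6-trimethoxyphenyl)-2H-chromene (racemic at C2) | CC(C)CC1=C(C(C)C)C(c2c(OC)cc(OC)cc2OC)Oc2cc(OC)cc(OC)c12
A4 | alternative 2 | (1E)-5-methyl-2-(propan-2-yl)-1-(2,4,6-trimethoxyphenyl)hex-1-en-3-one | CC(C)CC(=O)/C(C(C)C)=C/c1c(OC)cc(OC)cc1OC
A5 | alternative 2 | 3,5-dimethoxy-2-(trimethylsilyl)phenyl trifluoromethanesulfonate | COc1cc(OC)c([Si](C)(C)C)c(OS(=O)(=O)C(F)(F)F)c1
A6 | alternative 3 | 2-[(2R,3R,4S)-5,7-dimethoxy-4-(2-methylpropyl)-3-(propan-2-yl)-3,4-dihydro-2H-chromen-2-yl]-5-ethoxy-4,6-dimethyl-3-[(triisopropylsilyl)oxy]phenol | CC(C)C[C@@H]1c2c(OC)cc(OC)cc2O[C@@H](c2c(O)c(C)c(OCC)c(C)c2O[Si](C(C)C)(C(C)C)C(C)C)[C@@H]1C(C)C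
A7 | alternative 3 | {[(2R,3R,4S)-5,7-dimethoxy-4-(2-methylpropyl)-3-(propan-2-yl)-3,4-dihydro-2H-chromen-2-yl]ethynyloxy}triisopropylsilane | CC(C)C[C@@H]1c2c(OC)cc(OC)cc2O[C@@H](C#CO[Si](C(C)C)(C(C)C)C(C)C)[C@@H]1C(C)C
A8 | alternative 3 | 3-ethoxy-2,4-dimethylcyclobut-2-en-1-one (racemic) | CCOC1=C(C)C(=O)C1C
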